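**Stereochemistry:** the target has no stereocenters, so it is achiral and nothing needs to be set or protected.

**Assumptions**
- 1-Bromo-3,5-bis(benzyloxy)benzene is commercially available. Otherwise it is made from 5-bromoresorcinol, BnBr and K2CO3.
- Benzyl ethers protect the phenols because they come off by hydrogenolysis while the ring-A OMe survives.

## Retrosynthetic overview
1. The target comes from one-pot H2/Pd-C reduction of a tri-O-benzyl tetrayne. This saturates four C≡C bonds and cleaves three ArO–Bn bonds, leaving ArOMe.
2. Key bold step: a Cadiot–Chodkiewicz heterocoupling joins an aryl-capped bromoalkyne and an aryl-capped terminal alkyne into the central 1,3-diyne. The chain count is 2+3+4+3+2 = 14 carbons.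
3. Each aryl-capped half comes from Sonogashira mono-arylation of excess 1,6-heptadiyne. The ring-A bromide comes from 1,3-dibromo-5-methoxybenzene by lithiation–borylation–oxidation and then benzylation.
4. No rings are formed; both arenes are carried in from commercial materials.

## Forward route

**Step 1**
Reactants: **1** 1,3-dibromo-5-methoxybenzene; **2** hydrogen peroxide
Product: **3** 3-bromo-5-methoxyphenol
Conditions: 1) n-BuLi (1.0 equiv), THF/Et2O, −78 °C; 2) B(OMe)3; 3) 30% H2O2, 2 M NaOH, 0 °C → rt (one pot)
Reagents that add atoms: hydrogen peroxide, OO (supplies the phenol oxygen)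
Why: Mono Br/Li exchange on the symmetric dibromide, borylation, then oxidative deboronation (lithiation–borylation–oxidation) converts one C–Br into C–OH, while the other Br and the OMe survive.

**Step 2**
Reactants: **3** 3-bromo-5-methoxyphenol; **4** benzyl bromide
Product: **5** 1-(benzyloxy)-3-bromo-5-methoxybenzene
Conditions: BnBr, K2CO3, DMF, 60 °C
Reagents that add atoms: benzyl bromide, BrCc1ccccc1
Why: Williamson etherification gives the benzyl ether, which is removable later by hydrogenolysis and is stable to the base and organometallic conditions in between.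

**Step 3**
Reactants: **5** 1-(benzyloxy)-3-bromo-5-methoxybenzene; **6** 1,6-heptadiyne (4 equiv)
Product: **7** 1-(benzyloxy)-3-(hepta-1,6-diyn-1-yl)-5-methoxybenzene
Conditions: Pd(PPh3)2Cl2 (3 mol%), CuI (5 mol%), Et3N, THF, 60 °C, Ar
Reagents that add atoms: none
Why: Sonogashira coupling; the large excess of the symmetric diyne suppresses bis-arylation, and the aryl bromide couples selectively.

**Step 4**
Reactants: **8** 1-bromo-3,5-bis(benzyloxy)benzene; **6** 1,6-heptadiyne (4 equiv)
Product: **9** 1,3-bis(benzyloxy)-5-(hepta-1,6-diyn-1-yl)benzene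
Conditions: Pd(PPh3)2Cl2 (3 mol%), CuI (5 mol%), Et3N, THF, 60 °C, Ar
Reagents that add atoms: none
Why: The same Sonogashira mono-arylation as step 3 gives the ring-B half.

**Step 5**
Reactants: **7** 1-(benzyloxy)-3-(hepta-1,6-diyn-1-yl)-5-methoxybenzene; **10** N-bromosuccinimide
Product: **11** 1-(benzyloxy)-3-(7-bromohepta-1,6-diyn-1-yl)-5-methoxybenzene
Conditions: NBS (1.05 equiv), AgNO3 (10 mol%), acetone, rt, dark, 1 h
Reagents that add atoms: N-bromosuccinimide, O=C1CCC(=O)N1Br (supplies the Br)
Why: Ag(I) forms a silver acetylide at the terminal C–H only, and NBS brominates it (alkyne bromination); the internal aryl alkyne cannot form an acetylide.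

**Step 6**
Reactants: **11** bromoalkyne; **9** terminal alkyne (1.3 equiv)
Product: **12** 1-(benzyloxy)-3-[14-(3,5-bis(benzyloxy)phenyl)tetradeca-1,6,8,13-tetrayn-1-yl]-5-methoxybenzene
Conditions: CuCl (10 mol%), NH2OH·HCl, 70% aq. EtNH2, MeOH/THF, 0 °C → rt; slow addition of **11**
Reagents that add atoms: none
Why: Cadiot–Chodkiewicz heterocoupling; the copper acetylide of **9** couples with bromoalkyne **11** to give the unsymmetrical 1,3-diyne, hydroxylamine keeps copper as Cu(I), and slow addition of **11** with excess **9** limits homocoupling of **11**.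

**Step 7**
Reactants: **12** tri-O-benzyl tetrayne
Product: **13** target, 5-[14-(3,5-dihydroxyphenyl)tetradecyl]-3-methoxyphenol
Conditions: H2 (3 atm), 10% Pd/C, EtOAc/EtOH 1:1, rt, 24 h
Reagents that add atoms: none (only H is added)
Why: Pd-catalysed hydrogenation saturates all four C≡C bonds to CH2CH2 and hydrogenolyses the three aryl benzyl ethers (catalytic hydrogenation/hydrogenolysis), while the aryl methyl ether is inert.

## Compound list
1 | 1,3-dibromo-5-methoxybenzene | COc1cc(Br)cc(Br)c1 | starting material
2 | hydrogen peroxide | OO | starting material (reagent)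
3 | 3-bromo-5-methoxyphenol | COc1cc(O)cc(Br)c1 | intermediate
4 | benzyl bromide | BrCc1ccccc1 | starting material
5 | 1-(benzyloxy)-3-bromo-5-methoxybenzene | COc1cc(OCc2ccccc2)cc(Br)c1 | intermediate
6 | 1,6-heptadiyne | C#CCCCC#C | starting material
7 | 1-(benzyloxy)-3-(hepta-1,6-diyn-1-yl)-5-methoxybenzene | COc1cc(OCc2ccccc2)cc(C#CCCCC#C)c1 | intermediate
8 | 1-bromo-3,5-bis(benzyloxy)benzene | Brc1cc(OCc2ccccc2)cc(OCc2ccccc2)c1 | starting material
9 | 1,3-bis(benzyloxy)-5-(hepta-1,6-diyn-1-yl)benzene | C#CCCCC#Cc1cc(OCc2ccccc2)cc(OCc2ccccc2)c1 | intermediate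
10 | N-bromosuccinimide | O=C1CCC(=O)N1Br | starting material (reagent)
11 | 1-(benzyloxy)-3-(7-bromohepta-1,6-diyn-1-yl)-5-methoxybenzene | COc1cc(OCc2ccccc2)cc(C#CCCCC#CBr)c1 | intermediate
12 | 1-(benzyloxy)-3-[14-(3,5-bis(benzyloxy)phenyl)tetradeca-1,6,8,13-tetrayn-1-yl]-5-methoxybenzene | COc1cc(OCc2ccccc2)cc(C#CCCCC#CC#CCCCC#Cc2cc(OCc3ccccc3)cc(OCc3ccccc3)c2)c1 | intermediate
13 | 5-[14-(3,5-dihydroxyphenyl)tetradecyl]-3-methoxyphenol (CID16109872, achiral) | COc1cc(O)cc(CCCCCCCCCCCCCCc2cc(O)cc(O)c2)c1 | target

**Totals:** 7 steps. The longest linear sequence is 6 steps (1 → 3 → 5 → 7 → 11 → 12 → 13). The ring-B arm (8 → 9) is one step.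

## Three steps most likely to fail
1. **Step 6 (Cadiot–Chodkiewicz):** homocoupled symmetric diynes are hard to separate from the tetrayne.
   - Fallback (different approach): drop the diyne strategy and use sequential B-alkyl Suzuki couplings on 1,13-tetradecadiene. Hydroborate excess diene with 9-BBN, couple with the ring-A aryl bromide **5**, repeat with **8**, then H2/Pd-C.
2. **Step 5 (NBS/AgNO3 bromination):** the electron-rich dialkoxyarene may brominate on the ring.
   - Fallback (different approach): make the bromoalkyne from an aryl-free fragment, mono-TIPS-1,6-heptadiyne, and pair it with mono-TMS-1,6-heptadiyne in the Cadiot–Chodkiewicz coupling. Then install the two aryl groups by sequential Sonogashira couplings after selective TMS removal (K2CO3/MeOH) and TIPS removal (TBAF).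
3. **Steps 3/4 (mono-Sonogashira on a symmetric diyne):** bis-arylation or Glaser dimerization lowers the yield.
   - Fallback (different approach): make each half by alkylation instead. Prepare the arylacetylene from the ArCHO by Ohira–Bestmann homologation, deprotonate with n-BuLi, and alkylate with 5-iodo-1-(trimethylsilyl)pent-1-yne. Then remove the TMS group with K2CO3/MeOH.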